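**Direct plan and its weak points**

A direct plan would ring-expand 7-acetoxy-5-methylindan-1-one A1 with the aryl diazomethyl ketone A2 (BF3·OEt2, then DDQ) to the 1-aroyl-2-naphthol A3, would turn the aryl bromide of A3 into the hydroxylactam A4 by Pd(OAc)2-catalysed aminocarbonylation, and would close the furan last by a chiral-acid dehydrative spiro-N,O-ketalisation.
- The diazo ketone ring expansion would be weak: several steps go into a plain naphthalene, and it must select aryl over alkyl migration on a hindered, chelating ketone while the acyl diazo compound survives the Lewis acid.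
- The aminocarbonylation would be weak: oxidative addition into a doubly ortho-substituted bromide next to a diaryl ketone, with free naphthols and an excess of the amino alcohol competing (O-acylation, imine formation).
- The final spirocyclisation would be weak: the only stereocentre would be set last by an unprecedented reaction, and the N-acyliminium ion from A4 can be trapped by its own hydroxyethyl arm to the fused oxazolidine lactam A5, the usual fate of 2-hydroxyethyl amides of 2-acylbenzoic acids.

**Retrosynthetic overview** (ring A = methoxyarene, ring B = lactam, ring C = furan, rings D and E = naphthalene)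
- The target is an isomer of hemiketal 15: cutting C(spiro)–N and re-forming the oxazoline C–O bond turns the N-(2-hydroxyethyl) lactam (N2, C3=O, CH2CH2OH of ring B) into a 2-aryl-oxazoline, so ring B closes last, after ring C.
- 15 is cut at the C(spiro)–C7a bond into the ortho-lithiated oxazoline 3 (the lithium sits between OMe and oxazoline, which fixes the ring A pattern) and the peri-lactone 11, in which ring C is already closed.
- 11 comes from bought 6-methylnaphthalen-2-ol: C1 is formylated, then the peri C8–O bond of the naphtho[1,8-bc]furan is put onto the intact naphthalene by oxidation of the oxime (nitrosomethide 6π-electrocyclisation onto C8).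
- Ring order: naphthalene bought, then ring C, then ring B; there is no ring expansion, no Pd(OAc)2-catalysed carbonylation and no protecting group to remove in a separate step, and the hydroxyethyl oxygen stays locked in the oxazoline until the C–N bond exists, so the oxazolidine trap is excluded.

Key step: step 7

Assumptions: 6-methylnaphthalen-2-ol is taken as commercial; hemiketal 15, its open form 14 and its anhydro form 16 all lead to the same cation, and 15 is the form drawn; which antipode of the acid gives the (S) centre must be found by trial.

**Route**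

Step 1
Reactants: 1 3-methoxybenzonitrile; 2 2-aminoethanol
Product: 3 2-(3-methoxyphenyl)-4,5-dihydro-1,3-oxazole
Conditions: ZnCl2 (5 mol %), chlorobenzene, reflux
Reagents that add atoms: none
Why: Witte–Seeliger reaction (amidine formation on the ZnCl2-activated nitrile, ring closure by the hydroxyl, loss of ammonia); the oxazoline is the ortho-director for step 6 and the latent N-(2-hydroxyethyl) lactam for step 7; no stereocentre.

Step 2
Reactants: 4 6-methylnaphthalen-2-ol
Product: 5 2-hydroxy-6-methylnaphthalene-1-carbaldehyde
Conditions: MgCl2, Et3N, (CH2O)n, MeCN, reflux; aq. HCl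
Reagents that add atoms: paraformaldehyde (as formaldehyde) C=O
Why: Casnati–Skattebøl ortho-formylation: the naphtholate, held on magnesium as ArOMgCl, delivers formaldehyde to C1, the ortho position whose attack leaves ring E benzenoid, and a second formaldehyde oxidises the benzylic alkoxide to the aldehyde by hydride transfer.

Step 3
Reactants: 5 2-hydroxy-6-methylnaphthalene-1-carbaldehyde
Product: 6 (E)-2-hydroxy-6-methylnaphthalene-1-carbaldehyde oxime
Conditions: NH2OH·HCl, NaOAc, EtOH/H2O, rt
Reagents that add atoms: hydroxylamine hydrochloride Cl.NO
Why: Oxime condensation; the O–H···N hydrogen bond of the ortho-hydroxy oxime favours the (E) isomer that is carried into step 4.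

Step 4
Reactants: 6 (E)-2-hydroxy-6-methylnaphthalene-1-carbaldehyde oxime
Product: 8 8-methylnaphtho[1,8-de][1,2]oxazin-4-ol, via nitrosomethide 7 (not isolated)
Conditions: PhI(OAc)2 (1.0 equiv), THF, 0 °C → rt
Reagents that add atoms: none
Why: Known oxidative peri-cyclisation of 2-hydroxy-1-naphthaldehyde oximes: two-electron oxidation gives the o-naphthoquinone nitrosomethide 7, whose O=N–C=C1–C8a=C8 hetero-triene closes by 6π-electrocyclisation onto C8 (the only ring carbon the nitroso oxygen can reach), and tautomerisation restores the naphthol; this C–H oxygenation creates the peri C8–O bond of the target.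

Step 5
Reactants: 8 8-methylnaphtho[1,8-de][1,2]oxazin-4-ol
Product: 11 3-hydroxy-7-methyl-2H-naphtho[1,8-bc]furan-2-one, via dihydroxy nitrile 9 (not isolated), via imidate hydrochloride 10 (not isolated)
Conditions: DBU (0.2 equiv), MeCN, 50 °C; then conc. HCl/AcOH, 70 °C
Reagents that add atoms: water O
Why: Base-catalysed Kemp-type E2 opening of the cyclic O-aryl aldoxime gives the 2,8-dihydroxy-1-naphthonitrile; under HCl the peri hydroxyl adds to the adjacent nitrile carbon (intramolecular Pinner reaction, 5-exo-dig) and water hydrolyses the imidate salt to the peri-lactone, in which ring C is closed.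

Step 6
Reactants: 3 2-(3-methoxyphenyl)-4,5-dihydro-1,3-oxazole; 11 3-hydroxy-7-methyl-2H-naphtho[1,8-bc]furan-2-one
Product: 15 racemic 2-[2-(4,5-dihydro-1,3-oxazol-2-yl)-6-methoxyphenyl]-7-methyl-2H-naphtho[1,8-bc]furan-2,3-diol, via aryllithium 12 (not isolated), via silyl ether 13 (not isolated), via open keto diol 14 (not isolated)
Conditions: 3 (1.3 equiv), s-BuLi (1.25 equiv), TMEDA, THF, −78 °C; separately 11, (Me3Si)2NH, cat. Me3SiCl, THF, reflux, evaporate; add 13 to 12, −78 → −40 °C; H2O/MeOH, pH 7 buffer; no acidic silica
Reagents that add atoms: none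
Why: Directed ortho-metalation places lithium on the carbon between methoxy and oxazoline, and the aryllithium opens the strained aryl lactone only once because the adduct collapses to a doubly ortho-substituted diaryl ketone carrying a peri phenoxide; after neutral work-up the peri hydroxyl re-closes to hemiketal 15, whose labile centre is erased in step 7.

Step 7
Reactants: 15 racemic 2-[2-(4,5-dihydro-1,3-oxazol-2-yl)-6-methoxyphenyl]-7-methyl-2H-naphtho[1,8-bc]furan-2,3-diol
Product: 18 (S)-3′-hydroxy-2-(2-hydroxyethyl)-7-methoxy-7′-methylspiro[isoindoline-1,2′-naphtho[1,8-bc]furan]-3-one, via quinone methide 16 (not isolated), via spiro-oxazolinium ion 17 (not isolated)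
Conditions: TRIP [3,3′-bis(2,4,6-triisopropylphenyl)-1,1′-binaphthyl-2,2′-diyl hydrogen phosphate] (10 mol %, whichever enantiomer leads to the (S) spiro centre), dry toluene, no added water, no desiccant, −20 → 0 °C; cold filtration through basic alumina
Reagents that add atoms: none
Why: Proposed new method: the acid, resting as the oxazolinium phosphate, passes its proton to the hemiketal hydroxyl, water leaves with help from the furan oxygen and the ortho-naphthol to give the planar hydroxy-naphthofuranylium ion (protonated 16) hydrogen-bonded through its C3′–OH to the chiral phosphate, the freed oxazoline nitrogen adds to the cationic carbon, and the expelled water, delivered by the same phosphate, adds to the oxazolinium carbon of 17, whose orthoamide collapses with C–O cleavage to the lactam carbonyl and the free hydroxyethyl arm, so the net change is an isomerisation. The closest known reaction types are the racemic intramolecular N-alkylation of 2-aryl-oxazolines by an ortho benzylic electrophile with hydrolytic opening to N-(2-hydroxyethyl)isoindolinones, and chiral-phosphoric-acid-controlled additions of N–H and O–H nucleophiles to ortho-quinone methides and oxocarbenium ions (asymmetric N,O-acetalisation, spiroketalisation). Ring B closes by 5-exo-trig attack of nitrogen on the oxocarbenium carbon, while ring C stays intact. The only stereocentre, the spiro carbon, is set by the catalyst: ring A stands perpendicular to the flat cation, so the oxazoline nitrogen lies above or below it, the two ion-pair rotamers interconvert by rotation or by collapse to 15 and re-ionisation, and the phosphate pocket should let only one of them close (dynamic kinetic resolution). The step needs N-attack at the cationic carbon ahead of two other modes, and the substrate together with the water-free start should secure it: attack of the hemiketal hydroxyl on the oxazolinium carbon (the phthalide mode of ortho-hydroxyalkyl aryl oxazolines) must end in release of the amine, which a catalytic acid cannot pay for, whereas the doubly oxygen-stabilised cation forms reversibly at low acidity, and N-addition to the carbonyl of open form 14 is a reversible dead end because the only water present is the one molecule that ionisation sets free. The oxazoline oxygen is locked in its ring and the hydroxyethyl oxygen does not exist until the C–N bond is made, so no oxazolidine can form, and the basic oxazoline keeps the concentration of free acid low so that the product is not re-ionised.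

**Compound list**

1 | 3-methoxybenzonitrile | COc1cccc(C#N)c1 | starting material
2 | 2-aminoethanol | NCCO | starting material
3 | 2-(3-methoxyphenyl)-4,5-dihydro-1,3-oxazole | COc1cccc(C2=NCCO2)c1 | intermediate
4 | 6-methylnaphthalen-2-ol | Cc1ccc2cc(O)ccc2c1 | starting material
5 | 2-hydroxy-6-methylnaphthalene-1-carbaldehyde | Cc1ccc2c(C=O)c(O)ccc2c1 | intermediate
6 | (E)-2-hydroxy-6-methylnaphthalene-1-carbaldehyde oxime | Cc1ccc2c(/C=N/O)c(O)ccc2c1 | intermediate
7 | 6-methyl-1-(nitrosomethylidene)naphthalen-2(1H)-one (o-naphthoquinone nitrosomethide) | O=NC=C1C(=O)C=Cc2cc(C)ccc12 | intermediate (not isolated)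
8 | 8-methylnaphtho[1,8-de][1,2]oxazin-4-ol | Cc1cc2ccc(O)c3C=NOc(c1)c23 | intermediate
9 | 2,8-dihydroxy-6-methylnaphthalene-1-carbonitrile | N#Cc1c(O)ccc2cc(C)cc(O)c12 | intermediate (not isolated)
10 | 2-imino-7-methyl-2H-naphtho[1,8-bc]furan-3-ol hydrochloride | Cl.N=C1Oc2cc(C)cc3ccc(O)c1c23 | intermediate (not isolated)
11 | 3-hydroxy-7-methyl-2H-naphtho[1,8-bc]furan-2-one | O=C1Oc2cc(C)cc3ccc(O)c1c23 | intermediate
12 | [2-(4,5-dihydro-1,3-oxazol-2-yl)-6-methoxyphenyl]lithium | [Li]c1c(OC)cccc1C1=NCCO1 | intermediate (not isolated)
13 | 7-methyl-3-[(trimethylsilyl)oxy]-2H-naphtho[1,8-bc]furan-2-one | O=C1Oc2cc(C)cc3ccc(O[Si](C)(C)C)c1c23 | intermediate (not isolated)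
14 | [2-(4,5-dihydro-1,3-oxazol-2-yl)-6-methoxyphenyl](2,8-dihydroxy-6-methylnaphthalen-1-yl)methanone (open form of 15) | COc1cccc(C2=NCCO2)c1C(=O)c1c(O)ccc2cc(C)cc(O)c12 | intermediate (not isolated)
15 | racemic 2-[2-(4,5-dihydro-1,3-oxazol-2-yl)-6-methoxyphenyl]-7-methyl-2H-naphtho[1,8-bc]furan-2,3-diol | COc1cccc(C2=NCCO2)c1C1(O)Oc2cc(C)cc3ccc(O)c1c23 | intermediate
16 | 2-[2-(4,5-dihydro-1,3-oxazol-2-yl)-6-methoxyphenyl]-7-methyl-3H-naphtho[1,8-bc]furan-3-one (quinone methide, neutral form of the oxocarbenium ion) | COc1cccc(C2=NCCO2)c1C1=C2C(=O)C=Cc3cc(C)cc(O1)c23 | intermediate (not isolated)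
17 | (S)-3′-hydroxy-6-methoxy-7′-methyl-2,3-dihydrospiro[[1,3]oxazolo[2,3-a]isoindol-4-ium-5,2′-naphtho[1,8-bc]furan] (cation, paired with the phosphate of the catalyst) | COc1cccc2c1[C@]1(Oc3cc(C)cc4ccc(O)c1c34)[N+]1=C2OCC1 | intermediate (not isolated)
18 | (S)-3′-hydroxy-2-(2-hydroxyethyl)-7-methoxy-7′-methylspiro[isoindoline-1,2′-naphtho[1,8-bc]furan]-3-one | COc1cccc2c1[C@]1(Oc3cc(C)cc4ccc(O)c1c34)N(CCO)C2=O | target

**Count and risks**

Total steps: 7. Longest linear sequence: 6 (steps 2 to 7, from 6-methylnaphthalen-2-ol).

Steps most likely to fail:

1. Step 7 (proposed new method). The achiral background isomerisation could outrun the chiral ion pair, the product could re-ionise under the acid and lose enantiomeric purity, or adventitious water could let the reaction run through N-addition to the open ketone 14 and bypass the cation. The fallback sets out from 15 and gives up catalyst control. An achiral acid (pyridinium p-toluenesulfonate, wet THF, rt) would take the same cation through N-alkylation of the 2-aryl-oxazoline and hydrolysis of the N-alkyl-oxazolinium salt, both known reaction types, to the racemic spiro-lactam F1. Separation of the enantiomers on a chiral stationary phase (preparative supercritical-fluid chromatography) comes back to the route at 18; the unwanted antipode could be returned to the racemate by acid re-ionisation of its N,O-ketal and recycled.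

2. Step 4. The nitrosomethide 7 could close through the C2 oxygen instead (ortho-cyclisation to the isoxazole N-oxide) or dimerise, so that little peri product forms. The fallback sets out from 5 and installs the peri oxygen by halogenation and C–O coupling. O-Methylation (MeI, K2CO3) gives 2-methoxy-6-methylnaphthalene-1-carbaldehyde F2. Pd(OAc)2-catalysed, aldehyde-directed peri bromination with N-bromosuccinimide gives 8-bromo-2-methoxy-6-methylnaphthalene-1-carbaldehyde F3; C8 is also the ring position the methoxy group activates once C1 and C6 are occupied. Pinnick oxidation (NaClO2, NaH2PO4, 2-methyl-2-butene) gives 8-bromo-2-methoxy-6-methylnaphthalene-1-carboxylic acid F4. Ullmann-type lactonisation (CuI, Cs2CO3, DMF, heat) gives 3-methoxy-7-methyl-2H-naphtho[1,8-bc]furan-2-one F5, and BBr3 demethylation comes back to the route at 11.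

3. Step 6. s-BuLi could add to the C=N of the unsubstituted oxazoline or metalate the wrong site, the hindered aryllithium could add slowly to the lactone, and traces of acid during work-up could trigger premature racemic isomerisation. The fallback sets out from 11, used as its silyl ether 13, and makes the nucleophile without a deprotonation. Commercial 2-bromo-3-methoxybenzoic acid F6 is coupled with 2 to 2-bromo-N-(2-hydroxyethyl)-3-methoxybenzamide F7, which is cyclodehydrated (TsCl, Et3N, DMAP) to 2-(2-bromo-3-methoxyphenyl)-4,5-dihydro-1,3-oxazole F8. Bromine–magnesium exchange with iPrMgCl·LiCl at −20 °C gives [2-(4,5-dihydro-1,3-oxazol-2-yl)-6-methoxyphenyl]magnesium chloride F9, which is added to 13 and worked up as in step 6 to come back to the route at 15.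

**Further compounds**

F1 | step 7 | racemic 3′-hydroxy-2-(2-hydroxyethyl)-7-methoxy-7′-methylspiro[isoindoline-1,2′-naphtho[1,8-bc]furan]-3-one | COc1cccc2c1C1(Oc3cc(C)cc4ccc(O)c1c34)N(CCO)C2=O
F2 | step 4 | 2-methoxy-6-methylnaphthalene-1-carbaldehyde | COc1ccc2cc(C)ccc2c1C=O
F3 | step 4 | 8-bromo-2-methoxy-6-methylnaphthalene-1-carbaldehyde | COc1ccc2cc(C)cc(Br)c2c1C=O
F4 | step 4 | 8-bromo-2-methoxy-6-methylnaphthalene-1-carboxylic acid | COc1ccc2cc(C)cc(Br)c2c1C(=O)O
F5 | step 4 | 3-methoxy-7-methyl-2H-naphtho[1,8-bc]furan-2-one | COc1ccc2cc(C)cc3OC(=O)c1c23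
F6 | step 6 | 2-bromo-3-methoxybenzoic acid | COc1cccc(C(=O)O)c1Br
F7 | step 6 | 2-bromo-N-(2-hydroxyethyl)-3-methoxybenzamide | COc1cccc(C(=O)NCCO)c1Br
F8 | step 6 | 2-(2-bromo-3-methoxyphenyl)-4,5-dihydro-1,3-oxazole | COc1cccc(C2=NCCO2)c1Br
F9 | step 6 | [2-(4,5-dihydro-1,3-oxazol-2-yl)-6-methoxyphenyl]magnesium chloride | COc1cccc(C2=NCCO2)c1[Mg]Cl
A1 | direct plan | 7-acetoxy-5-methylindan-1-one (6-methyl-3-oxo-2,3-dihydro-1H-inden-4-yl acetate) | CC(=O)Oc1cc(C)cc2c1C(=O)CC2
A2 | direct plan | 1-(2-bromo-6-methoxyphenyl)-2-diazoethan-1-one | [N-]=[N+]=CC(=O)c1c(Br)cccc1OC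
A3 | direct plan | 8-(2-bromo-6-methoxybenzoyl)-7-hydroxy-3-methylnaphthalen-1-yl acetate | CC(=O)Oc1cc(C)cc2ccc(O)c(C(=O)c3c(Br)cccc3OC)c12
A4 | direct plan | racemic 3-(2,8-dihydroxy-6-methylnaphthalen-1-yl)-3-hydroxy-2-(2-hydroxyethyl)-4-methoxyisoindolin-1-one | COc1cccc2c1C(O)(c1c(O)ccc3cc(C)cc(O)c13)N(CCO)C2=O
A5 | direct plan | 9b-(2,8-dihydroxy-6-methylnaphthalen-1-yl)-9-methoxy-2,3-dihydro[1,3]oxazolo[2,3-a]isoindol-5(9bH)-one | COc1cccc2c1C1(c3c(O)ccc4cc(C)cc(O)c34)OCCN1C2=O
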